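**Retrosynthetic overview**
- The target is cut between ring carbon C3 and chain carbon C1'. C3 is normally the nucleophilic enol carbon of the hydroxyquinone; here it is used as an electrophile, as its phenyliodonium ylide (an enolonium equivalent), and the chain is the nucleophile as a B-alkyl-9-BBN.
- The ylide comes from 2-hydroxy-5-methoxy-1,4-benzoquinone, made by mono-hydrolysis of symmetrical 2,5-dimethoxy-1,4-benzoquinone, so the ring regiochemistry cannot go wrong.
- The borane comes from terminal-selective hydroboration of (8Z,11Z)-pentadeca-1,8,11-triene, which comes from all-cis semi-hydrogenation of pentadeca-1,8,11-triyne, itself from copper-catalysed propargylation of nona-1,8-diyne with 1-bromohex-2-yne.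
- No ring is formed: the six-membered quinone ring is bought intact. Both Z alkenes are set in one hydrogenation.

Assumption: the target has no stereocentre and is achiral, so "single enantiomer" is read as the single (8Z,11Z) geometric isomer shown.

**Route**

Step 1
Reactants: 1 nona-1,8-diyne (3 equiv); 2 1-bromohex-2-yne (1 equiv)
Product: 3 pentadeca-1,8,11-triyne
Conditions: CuI (10 mol %), n-Bu4NCl (10 mol %), K2CO3 (1.5 equiv), DMF, 25 °C, Ar; excess 1 recovered by distillation
Reagents that add atoms: none
Why: Copper-catalysed propargylic substitution by a terminal alkyne (Jeffery coupling through a copper acetylide) gives the skipped diyne, and the threefold excess of the symmetrical diyne holds it at mono-alkylation.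

Step 2
Reactants: 3 pentadeca-1,8,11-triyne
Product: 4 (8Z,11Z)-pentadeca-1,8,11-triene
Conditions: H2 (1 atm, stopped at 3.0 equiv uptake), Pd/CaCO3 poisoned with Pb(OAc)2, quinoline, EtOAc, 10 °C
Reagents that add atoms: none
Why: Lindlar semi-hydrogenation delivers H2 syn on the poisoned palladium surface, so both internal alkynes become Z alkenes and the terminal alkyne becomes the vinyl group.

Step 3
Reactants: 5 2,5-dimethoxy-1,4-benzoquinone
Product: 6 2-hydroxy-5-methoxy-1,4-benzoquinone
Conditions: 1 M NaOH (1.1 equiv), H2O/THF, 25 °C; then 2 M HCl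
Reagents that add atoms: sodium hydroxide, [Na+].[OH-]
Why: Addition–elimination of hydroxide at one vinylogous ester carbon (vinylogous saponification) stops after one methoxy group because the resulting vinylogous carboxylate anion resists a second attack, and the symmetry of 5 allows only one product.

Step 4
Reactants: 6 2-hydroxy-5-methoxy-1,4-benzoquinone
Product: 7 5-methoxy-2-oxido-3-(phenyliodonio)-1,4-benzoquinone (phenyliodonium ylide of 6)
Conditions: PhI(OAc)2 (1.05 equiv), CH2Cl2, 0 → 25 °C, dark; precipitate filtered
Reagents that add atoms: (diacetoxyiodo)benzene, CC(=O)OI(OC(C)=O)c1ccccc1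
Why: Iodonium ylide formation, as for 1,3-dicarbonyl compounds and other hydroxyquinones, occurs when the enol carbon C3 attacks trivalent iodine with loss of two AcOH, which fixes the site at C3 and turns this nucleophilic carbon into an electrophile.

Step 5
Reactants: 4 (8Z,11Z)-pentadeca-1,8,11-triene (1.4 equiv); 7 5-methoxy-2-oxido-3-(phenyliodonio)-1,4-benzoquinone (1.0 equiv)
Product: 9 sorgoleone-360 [2-hydroxy-5-methoxy-3-((8Z,11Z)-pentadeca-8,11-dien-1-yl)-1,4-benzoquinone], via B-pentadecadienyl-9-BBN 8 (not isolated)
Conditions: 9-BBN (1.3 equiv), THF, 0 → 25 °C; then 3 M aq K3PO4 (3 equiv), 7, Pd(dppf)Cl2 (5 mol %), AsPh3 (10 mol %), DMF, 25 °C, degassed, dark; then 1 M HCl, air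
Reagents that add atoms: 9-borabicyclo[3.3.1]nonane (9-BBN), B1C2CCCC1CCC2 (its boron and ring carbons are in 8 only; 9 keeps one hydrogen from it)
Why: Proposed new method: B-alkyl Suzuki–Miyaura coupling of a hydroxyquinone iodonium ylide used as an enolonium equivalent, in which 9-BBN hydroborates only the terminal alkene (anti-Markovnikov), zerovalent palladium inserts into the C3–I bond with iodobenzene as leaving group, the hydroxide-activated borane transmetalates and reductive elimination joins C3 to C1' at 25 °C without touching either Z alkene; the closest known chemistry is the palladium-catalysed Stille and Suzuki coupling of hydroxyquinone phenyliodonium ylides with aryl stannanes and boronic acids, and the room-temperature B-alkyl Suzuki coupling of alkenyl iodides and iodonium salts.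

**Compound list**
1 | nona-1,8-diyne | C#CCCCCCC#C | starting material
2 | 1-bromohex-2-yne | CCCC#CCBr | starting material
3 | pentadeca-1,8,11-triyne | C#CCCCCCC#CCC#CCCC | intermediate
4 | (8Z,11Z)-pentadeca-1,8,11-triene | C=CCCCCC/C=C\C/C=C\CCC | intermediate
5 | 2,5-dimethoxy-1,4-benzoquinone | COC1=CC(=O)C(OC)=CC1=O | starting material
6 | 2-hydroxy-5-methoxy-1,4-benzoquinone | COC1=CC(=O)C(O)=CC1=O | intermediate
7 | 5-methoxy-2-oxido-3-(phenyliodonio)-1,4-benzoquinone | COC1=CC(=O)C([O-])=C([I+]c2ccccc2)C1=O | intermediate
8 | 9-[(8Z,11Z)-pentadeca-8,11-dien-1-yl]-9-borabicyclo[3.3.1]nonane | CCC/C=C\C/C=C\CCCCCCCB1C2CCCC1CCC2 | intermediate (not isolated)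
9 | sorgoleone-360, 2-hydroxy-5-methoxy-3-[(8Z,11Z)-pentadeca-8,11-dien-1-yl]-1,4-benzoquinone | CCC/C=C\C/C=C\CCCCCCCC1=C(O)C(=O)C=C(OC)C1=O | target

**Totals**
Total step count: 5. Longest linear sequence: 3 steps (steps 1, 2, 5 or steps 3, 4, 5).

**Steps most likely to fail, with fallbacks**

Step 5 is the riskiest: the ylide may ring-contract or be reduced by the borane before palladium inserts, and B-alkyl transfer to this electrophile is untested. The fallback forms the same C3–C1' bond at the arene oxidation level. It sets out from borane 8, generated from 4 as in step 5. Commercial 1,2,4,5-tetramethoxybenzene is brominated (NBS, MeCN, 0 °C) to 3-bromo-1,2,4,5-tetramethoxybenzene F1. B-alkyl Suzuki coupling of F1 with 8 (Pd(OAc)2, SPhos, aq K3PO4, THF, 60 °C) gives 3-[(8Z,11Z)-pentadeca-8,11-dien-1-yl]-1,2,4,5-tetramethoxybenzene F2. Oxidative demethylation with (NH4)2Ce(NO3)6 in MeCN/H2O at 0 °C gives 2,5-dimethoxy-3-[(8Z,11Z)-pentadeca-8,11-dien-1-yl]-1,4-benzoquinone F3. Brief treatment with 70% HClO4 in CH2Cl2 at 25 °C is expected to hydrolyse the methoxy group flanked by the alkyl chain, which brings the sequence back to the route at 9. That regioselectivity is the weak point of the fallback; the regioisomeric hydroxyquinone, if formed, would have to be separated.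

Step 2 is next: three alkynes must be reduced in one pot, and the new vinyl group can over-reduce while the last internal alkyne is still reacting. The fallback brings in the terminal alkene ready-made, so only two internal alkynes are reduced. It sets out from 2. Commercial 7-bromohept-1-ene and LiC≡CH·H2NCH2CH2NH2 in DMSO at 15 °C give non-1-en-8-yne F4. The copper-catalysed coupling of step 1, now between F4 and 2 in a 1:1 ratio, gives pentadec-1-ene-8,11-diyne F5. Semi-reduction with H2 over P-2 nickel boride (Ni(OAc)2·4H2O, NaBH4, ethylenediamine, EtOH), which leaves terminal alkenes alone, comes back to the route at 4. This also removes the statistical mono-coupling of step 1.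

Step 4 is third: a benzoquinone iodonium ylide with a free ring position may be too labile to isolate cleanly. The fallback replaces the ylide by a simple α-iodo enol as the electrophile. It sets out from 6. Iodination (I2, morpholine, aq K2CO3, 25 °C, then acidification) gives 2-hydroxy-3-iodo-5-methoxy-1,4-benzoquinone F6. F6 takes the place of 7 in the palladium-catalysed coupling with borane 8 (Pd(dppf)Cl2, aq K3PO4, THF/DMF, 40 °C, then 1 M HCl) and comes back to the route at 9.

**Further compounds**
F1 | step 5 | 3-bromo-1,2,4,5-tetramethoxybenzene | COc1cc(OC)c(OC)c(Br)c1OC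
F2 | step 5 | 3-[(8Z,11Z)-pentadeca-8,11-dien-1-yl]-1,2,4,5-tetramethoxybenzene | COc1cc(OC)c(OC)c(CCCCCCC/C=C\C/C=C\CCC)c1OC
F3 | step 5 | 2,5-dimethoxy-3-[(8Z,11Z)-pentadeca-8,11-dien-1-yl]-1,4-benzoquinone | COC1=CC(=O)C(OC)=C(CCCCCCC/C=C\C/C=C\CCC)C1=O
F4 | step 2 | non-1-en-8-yne | C=CCCCCCC#C
F5 | step 2 | pentadec-1-ene-8,11-diyne | C=CCCCCCC#CCC#CCCC
F6 | step 4 | 2-hydroxy-3-iodo-5-methoxy-1,4-benzoquinone | COC1=CC(=O)C(O)=C(I)C1=O
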